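The α-methylene-γ-butyrolactone ring is cut across its carboxyl group: the carbonyl carbon C16 and the ring oxygen come from carbon dioxide, inserted between the alkenyl carbon C15 (bearing the exocyclic CH2) and the allylic carbon C2, both attached to C1 of the 14-membered ring. The precursor is the carbocycle carrying a 1-borylvinyl group on C1 and a chloride of inverted configuration on C2. Copper-catalysed carboxylation of the C15–B bond and displacement of chloride by the new carboxylate (5-exo-tet, inversion) build the cis-fused lactone in one operation. The carbocycle is closed by a borylative allene–aldehyde coupling that sets C1, C2 and the C15–B bond together.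

Key step: step 9

Remark: atoms carry cembrane numbers throughout (C1 = ring CH bearing C15, C2 = ring CH bearing the lactone oxygen, C13 = acetoxy carbon, C16 = lactone carbonyl carbon, C17 = exocyclic methylene, C18–C20 = methyls on C4, C8, C12), and nerylacetone is assumed to be bought as the pure (5Z) isomer, which supplies the 7Z olefin.

Step 1
Reactants: 1 nerylacetone [(5Z)-6,10-dimethylundeca-5,9-dien-2-one]; 2 diethyl [2-(methoxy(methyl)amino)-2-oxoethyl]phosphonate
Product: 3 (2E,6Z)-N-methoxy-N,3,7,11-tetramethyldodeca-2,6,10-trienamide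
Conditions: NaH, THF, 0 °C then 65 °C; minor 2Z isomer removed by chromatography
Reagents that add atoms: none
Why: Horner–Wadsworth–Emmons olefination of the methyl ketone should give mainly the (2E)-enamide (amide trans to the larger C5 chain) and installs C2 as a masked aldehyde, while the Z olefin of 1 is not touched.

Step 2
Reactants: 3
Product: 5 (2E,6Z,10E)-N-methoxy-N,3,7,11-tetramethyl-12-oxododeca-2,6,10-trienamide, via allylic alcohol 4 (not isolated)
Conditions: SeO2 (0.3 equiv), t-BuOOH, salicylic acid (cat.), CH2Cl2, 0 °C to rt; filtration, then MnO2, CH2Cl2, rt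
Reagents that add atoms: selenium dioxide, O=[Se]=O (oxygen donor, turned over by tert-butyl hydroperoxide, CC(C)(C)OO)
Why: Riley allylic oxidation (ene reaction, then [2,3]-sigmatropic shift) should attack the E-methyl group of the terminal, most electron-rich trisubstituted olefin and spare the deactivated enamide olefin, and MnO2 then takes the allylic alcohol to the (10E)-enal that becomes C13.

Step 3
Reactants: 5; 6 allenylboronic acid pinacol ester
Product: 7 (2E,6Z,10E,12S)-12-hydroxy-N-methoxy-N,3,7,11-tetramethylpentadeca-2,6,10-trien-14-ynamide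
Conditions: (S)-TRIP [(S)-3,3'-bis(2,4,6-triisopropylphenyl)-BINOL hydrogen phosphate] (10 mol %), 4 Å MS, toluene, 0 °C; aqueous work-up
Reagents that add atoms: none
Why: Chiral-phosphoric-acid-catalysed propargylboration (SE2' through a closed six-membered transition state) is chemoselective for the aldehyde, and the (S)-acid is chosen to deliver the propargyl group to the Si face, which sets C13 on purpose as the epimer of the target acetate carbon.

Step 4
Reactants: 7
Product: 8 (2E,6Z,10E,12S)-12-[(tert-butyldimethylsilyl)oxy]-N-methoxy-N,3,7,11-tetramethylpentadeca-2,6,10-trien-14-ynamide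
Conditions: TBSCl, imidazole, DMF, rt
Reagents that add atoms: tert-butyldimethylsilyl chloride, CC(C)(C)[Si](C)(C)Cl
Why: Standard silylation masks the C13 hydroxyl, which would otherwise protonate the allylcopper of step 7 and compete in the chlorination of step 8.

Step 5
Reactants: 8
Product: 10 (2E,6Z,10E,12S)-12-[(tert-butyldimethylsilyl)oxy]-N-methoxy-N,3,7,11-tetramethylhexadeca-2,6,10,14,15-pentaenamide, via propargylic amine 9 (not isolated)
Conditions: (CH2O)n, Cy2NH, CuI (0.5 equiv), 1,4-dioxane, reflux
Reagents that add atoms: formaldehyde (as paraformaldehyde), C=O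
Why: Crabbé homologation (copper-mediated Mannich coupling of the terminal alkyne, then intramolecular hydride transfer with loss of the imine) turns C≡CH into the terminal allene CH=C=CH2 and adds C17 without touching the silyl ether, the amide or C13.

Step 6
Reactants: 10
Product: 11 (2E,6Z,10E,12S)-12-[(tert-butyldimethylsilyl)oxy]-3,7,11-trimethylhexadeca-2,6,10,14,15-pentaenal
Conditions: i-Bu2AlH (1.2 equiv), THF, −78 °C; aq. potassium sodium tartrate
Reagents that add atoms: none
Why: Reduction of the Weinreb amide stops at the chelated tetrahedral aluminate, which should release the (2E)-enal (C2) on work-up with the allene intact.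

Step 7
Reactants: 11
Product: 13 (1S,13S)-13-[(tert-butyldimethylsilyl)oxy]-15-(pinacolatoboryl)-16-norcembra-3E,7Z,11E,15(17)-tetraen-2-ol with the 2-OH syn to C14, via allylcopper intermediate 12 (not isolated)
Conditions: B2pin2 (1.2 equiv), CuCl (10 mol %), chiral bisphosphine Ph-BPE (11 mol %; enantiomer chosen for Re-face addition to C2), NaOt-Bu (20 mol %), THF, 22 °C, syringe-pump addition of 11 (final 2 mM); aq. NH4Cl
Reagents that add atoms: bis(pinacolato)diboron, CC1(C)OB(OC1(C)C)B1OC(C)(C)C(C)(C)O1
Why: In this copper-catalysed borylative allene–aldehyde coupling the ligated Cu–Bpin should add across the terminal C15=C17 bond (boron to the central carbon C15, anti to C14) to give the (Z)-2-boryl-allylcopper, which adds through C1 to the aldehyde C2 in a chair transition state, so that the 14-membered ring closes under pseudo-dilution as the 1,2-syn adduct while the chiral ligand fixes the absolute configuration of C1 and C2 by Re-face attack.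

Step 8
Reactants: 13
Product: 14 (1S,13S)-13-[(tert-butyldimethylsilyl)oxy]-2-chloro-15-(pinacolatoboryl)-16-norcembra-3E,7Z,11E,15(17)-tetraene with the 2-Cl anti to C14
Conditions: PPh3, Cl3CC(O)CCl3, CH2Cl2, −20 to 0 °C; used at once
Reagents that add atoms: hexachloroacetone, ClC(Cl)(Cl)C(=O)C(Cl)(Cl)Cl
Why: Appel-type chlorination through the alkoxyphosphonium salt should proceed by SN2 with inversion at C2 and, under these non-ionising conditions, without allylic transposition.

Step 9
Reactants: 14
Product: 16 (1S,2S,13S)-13-[(tert-butyldimethylsilyl)oxy]cembra-3E,7Z,11E,15(17)-tetraen-16,2-olide, via potassium carboxylate 15 (not isolated)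
Conditions: (IPr)CuCl {chloro[1,3-bis(2,6-diisopropylphenyl)imidazol-2-ylidene]copper} (10 mol %), t-BuOK (1.05 equiv, added at −20 °C), CO2 (1 atm), THF, 20 to 65 °C
Reagents that add atoms: carbon dioxide, O=C=O
Why: t-BuOK converts the alkenyl-Bpin into its borate, which transmetalates to the copper carbene complex; CO2 inserts into the Cu–C15 bond (making C15–C16), and exchange with further borate releases the potassium carboxylate 15 and returns the copper alkoxide. The carboxylate oxygen then displaces the allylic chloride at C2 from the rear (making O–C2), so both bonds of the lactone carboxyl unit form in one flask. The closest known reactions are the copper-carbene-catalysed carboxylation of alkenylboronic esters with CO2 and the SN2 lactonisation of γ-halo carboxylates. The lactone ring closes in the 5-exo-tet mode. No new stereocentre is created: C2 is inverted stereospecifically, so the chloride anti to C14 gives the cis ring fusion at C1/C2, and C1 and C13 are not touched. The step needs CO2 capture by the alkenylcopper to outrun 1,3-elimination or allylic substitution, and O-attack at C2 rather than at C4 (SN2', seven-membered ring); the CO2 atmosphere, the 1,3-placement of C15 and C2 on C1, the preference for five-ring closure and the binding of the alkoxide as borate (which holds back E2 loss of HCl) should secure this.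

Step 10
Reactants: 16
Product: 17 (1S,2S,13S)-13-hydroxycembra-3E,7Z,11E,15(17)-tetraen-16,2-olide
Conditions: HF·pyridine, pyridine, THF, 0 °C to rt
Reagents that add atoms: none
Why: Acidic fluoride desilylation frees the C13 alcohol without forming an alkoxide that could add to the methylene lactone.

Step 11
Reactants: 17
Product: 18 (1S,2S,11S,12S,13S)-11,12-epoxy-13-hydroxycembra-3E,7Z,15(17)-trien-16,2-olide
Conditions: VO(acac)2 (5 mol %), t-BuOOH, CH2Cl2, 0 °C
Reagents that add atoms: tert-butyl hydroperoxide, CC(C)(C)OO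
Why: Hydroxyl-directed vanadium-catalysed epoxidation should touch only the C11=C12 olefin (the only one allylic to a free OH) and, because of A(1,2) strain from the C20 methyl, give the erythro epoxy alcohol, which sets C11 and C12 from C13.

Step 12
Reactants: 18
Product: 19 (1S,2S,11S,12R,13R)-13-acetoxy-11,12-epoxycembra-3E,7Z,15(17)-trien-16,2-olide (CNP0146076.3)
Conditions: PPh3, DIAD, AcOH, THF, 0 °C to rt
Reagents that add atoms: acetic acid, CC(=O)O
Why: In the Mitsunobu esterification acetate displaces the oxyphosphonium group by SN2, which inverts C13 and turns the erythro epoxy alcohol into the threo acetate of the target.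

Compound list
1 | nerylacetone, (5Z)-6,10-dimethylundeca-5,9-dien-2-one | CC(=O)CC/C=C(/C)CCC=C(C)C | starting material
2 | diethyl [2-(methoxy(methyl)amino)-2-oxoethyl]phosphonate | CCOP(=O)(CC(=O)N(C)OC)OCC | starting material
3 | (2E,6Z)-N-methoxy-N,3,7,11-tetramethyldodeca-2,6,10-trienamide | CON(C)C(=O)/C=C(\C)CC/C=C(/C)CCC=C(C)C | intermediate
4 | (2E,6Z,10E)-12-hydroxy-N-methoxy-N,3,7,11-tetramethyldodeca-2,6,10-trienamide (not isolated) | CON(C)C(=O)/C=C(\C)CC/C=C(/C)CC/C=C(\C)CO | intermediate
5 | (2E,6Z,10E)-N-methoxy-N,3,7,11-tetramethyl-12-oxododeca-2,6,10-trienamide | CON(C)C(=O)/C=C(\C)CC/C=C(/C)CC/C=C(\C)C=O | intermediate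
6 | allenylboronic acid pinacol ester | C=C=CB1OC(C)(C)C(C)(C)O1 | starting material
7 | (2E,6Z,10E,12S)-12-hydroxy-N-methoxy-N,3,7,11-tetramethylpentadeca-2,6,10-trien-14-ynamide | CON(C)C(=O)/C=C(\C)CC/C=C(/C)CC/C=C(\C)[C@@H](O)CC#C | intermediate
8 | (2E,6Z,10E,12S)-12-[(tert-butyldimethylsilyl)oxy]-N-methoxy-N,3,7,11-tetramethylpentadeca-2,6,10-trien-14-ynamide | CON(C)C(=O)/C=C(\C)CC/C=C(/C)CC/C=C(\C)[C@@H](O[Si](C)(C)C(C)(C)C)CC#C | intermediate
9 | (2E,6Z,10E,12S)-12-[(tert-butyldimethylsilyl)oxy]-16-(dicyclohexylamino)-N-methoxy-N,3,7,11-tetramethylhexadeca-2,6,10-trien-14-ynamide (not isolated) | CON(C)C(=O)/C=C(\C)CC/C=C(/C)CC/C=C(\C)[C@@H](O[Si](C)(C)C(C)(C)C)CC#CCN(C1CCCCC1)C1CCCCC1 | intermediate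
10 | (2E,6Z,10E,12S)-12-[(tert-butyldimethylsilyl)oxy]-N-methoxy-N,3,7,11-tetramethylhexadeca-2,6,10,14,15-pentaenamide | CON(C)C(=O)/C=C(\C)CC/C=C(/C)CC/C=C(\C)[C@@H](O[Si](C)(C)C(C)(C)C)CC=C=C | intermediate
11 | (2E,6Z,10E,12S)-12-[(tert-butyldimethylsilyl)oxy]-3,7,11-trimethylhexadeca-2,6,10,14,15-pentaenal | O=C/C=C(\C)CC/C=C(/C)CC/C=C(\C)[C@@H](O[Si](C)(C)C(C)(C)C)CC=C=C | intermediate
12 | (Z)-2-boryl-allylcopper formed from 11 (Cu on C17, Bpin on C15, C14 cis to C17; bisphosphine on copper not drawn; not isolated) | O=C/C=C(\C)CC/C=C(/C)CC/C=C(\C)[C@@H](O[Si](C)(C)C(C)(C)C)C/C=C(\C[Cu])B1OC(C)(C)C(C)(C)O1 | intermediate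
13 | (1S,13S)-13-[(tert-butyldimethylsilyl)oxy]-15-(pinacolatoboryl)-16-norcembra-3E,7Z,11E,15(17)-tetraen-2-ol, 2-OH syn to C14 | C=C(B1OC(C)(C)C(C)(C)O1)[C@H]2[C@@H](O)/C=C(\C)CC/C=C(/C)CC/C=C(\C)[C@@H](O[Si](C)(C)C(C)(C)C)C2 | intermediate
14 | (1S,13S)-13-[(tert-butyldimethylsilyl)oxy]-2-chloro-15-(pinacolatoboryl)-16-norcembra-3E,7Z,11E,15(17)-tetraene, 2-Cl anti to C14 | C=C(B1OC(C)(C)C(C)(C)O1)[C@H]2[C@H](Cl)/C=C(\C)CC/C=C(/C)CC/C=C(\C)[C@@H](O[Si](C)(C)C(C)(C)C)C2 | intermediate
15 | potassium (1S,13S)-13-[(tert-butyldimethylsilyl)oxy]-2-chlorocembra-3E,7Z,11E,15(17)-tetraen-16-oate, 2-Cl anti to C14 (not isolated) | C=C(C(=O)[O-])[C@H]1[C@H](Cl)/C=C(\C)CC/C=C(/C)CC/C=C(\C)[C@@H](O[Si](C)(C)C(C)(C)C)C1.[K+] | intermediate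
16 | (1S,2S,13S)-13-[(tert-butyldimethylsilyl)oxy]cembra-3E,7Z,11E,15(17)-tetraen-16,2-olide (cis-fused lactone) | C=C1C(=O)O[C@H]2/C=C(\C)CC/C=C(/C)CC/C=C(\C)[C@@H](O[Si](C)(C)C(C)(C)C)C[C@@H]12 | intermediate
17 | (1S,2S,13S)-13-hydroxycembra-3E,7Z,11E,15(17)-tetraen-16,2-olide | C=C1C(=O)O[C@H]2/C=C(\C)CC/C=C(/C)CC/C=C(\C)[C@@H](O)C[C@@H]12 | intermediate
18 | (1S,2S,11S,12S,13S)-11,12-epoxy-13-hydroxycembra-3E,7Z,15(17)-trien-16,2-olide (erythro epoxy alcohol) | C=C1C(=O)O[C@H]2/C=C(\C)CC/C=C(/C)CC[C@@H]3O[C@@]3(C)[C@@H](O)C[C@@H]12 | intermediate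
19 | (1S,2S,11S,12R,13R)-13-acetoxy-11,12-epoxycembra-3E,7Z,15(17)-trien-16,2-olide | C=C1C(=O)O[C@H]2/C=C(\C)CC/C=C(/C)CC[C@@H]3O[C@@]3(C)[C@H](OC(C)=O)C[C@@H]12 | target

Total step count: 12. Longest linear sequence: 12 steps (from nerylacetone 1).

Steps most likely to fail

Step 7 (ring closure). The allylcopper may be captured by a second aldehyde molecule before it cyclises (oligomerisation), the boryl-copper may add to the enal, or facial control may be weak in the macrocyclic transition state, and the syn sense of addition is assumed from the chair model. The fallback sets out from allene 10 and comes back at 13. Diboration of the terminal allene double bond of 10 with B2pin2 under Pt(dba)2/PCy3 catalysis (toluene, 50 °C) should give the (Z)-allyl/alkenyl bis(boronate) amide F1, whose geometry can be checked. Reduction with i-Bu2AlH at −78 °C should give the aldehyde bis(boronate) F2, in which the hindered pinacol allylboronate reacts only slowly with the enal at rt. Heating F2 at high dilution (toluene, 80 °C, optionally with a chiral phosphoric acid) should close the ring by uncatalysed allylboration through the chair transition state of the Z-allylboronate and give 13 after aqueous work-up.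

Step 9 (key step). The allylic chloride may be lost before CO2 is captured, by base-induced elimination of HCl or by 1,3-elimination from the borate or the alkenylcopper, or the pinacol boronate may transmetalate too slowly. The fallback sets out from 13 and comes back at 16, and forms the same two bonds through an alkenyllithium at low temperature. Iododeboronation of 13 (NaOMe, then I2, THF/MeOH, −78 °C) should give the alkenyl iodide alcohol F3. Chlorination with PPh3/hexachloroacetone should give the iodo chloride F4 with inversion at C2. Iodine–lithium exchange (t-BuLi, 2.1 equiv, Et2O/pentane, −100 °C), quenching with CO2 and warming with DMPU should let the lithium carboxylate displace chloride at C2 to give 16.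

Step 8 (chlorination). The alkoxyphosphonium or the chloride itself may ionise to the methyl-stabilised allyl cation, which would bring allylic transposition or epimerisation at C2, or elimination to the diene. The fallback sets out from 13 and comes back at 16 without a halide. Methyl chloroformate and pyridine should convert 13 with retention into the allylic methyl carbonate F5. Carboxylation of the alkenylboronate [(IPr)CuCl, CsF, CO2, DMF, 60 °C] and then Pd(PPh3)4 (5 mol %) in the same flask should ionise the carbonate with inversion (zerovalent palladium) and let the caesium carboxylate attack C2 of the allyl complex with a second inversion; net retention from the syn carbonate gives the cis-fused lactone 16.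

Further compounds
F1 | step 7 | (2E,6Z,10E,12S,14Z)-12-[(tert-butyldimethylsilyl)oxy]-N-methoxy-N,3,7,11-tetramethyl-15,16-bis(pinacolatoboryl)hexadeca-2,6,10,14-tetraenamide | CON(C)C(=O)/C=C(\C)CC/C=C(/C)CC/C=C(\C)[C@@H](O[Si](C)(C)C(C)(C)C)C/C=C(\CB1OC(C)(C)C(C)(C)O1)B1OC(C)(C)C(C)(C)O1
F2 | step 7 | (2E,6Z,10E,12S,14Z)-12-[(tert-butyldimethylsilyl)oxy]-3,7,11-trimethyl-15,16-bis(pinacolatoboryl)hexadeca-2,6,10,14-tetraenal | O=C/C=C(\C)CC/C=C(/C)CC/C=C(\C)[C@@H](O[Si](C)(C)C(C)(C)C)C/C=C(\CB1OC(C)(C)C(C)(C)O1)B1OC(C)(C)C(C)(C)O1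
F3 | step 9 | (1R,13S)-13-[(tert-butyldimethylsilyl)oxy]-15-iodo-16-norcembra-3E,7Z,11E,15(17)-tetraen-2-ol, 2-OH syn to C14 | C=C(I)[C@H]1[C@@H](O)/C=C(\C)CC/C=C(/C)CC/C=C(\C)[C@@H](O[Si](C)(C)C(C)(C)C)C1
F4 | step 9 | (1R,13S)-13-[(tert-butyldimethylsilyl)oxy]-2-chloro-15-iodo-16-norcembra-3E,7Z,11E,15(17)-tetraene, 2-Cl anti to C14 | C=C(I)[C@H]1[C@H](Cl)/C=C(\C)CC/C=C(/C)CC/C=C(\C)[C@@H](O[Si](C)(C)C(C)(C)C)C1
F5 | step 8 | methyl carbonate of 13 (carbonate oxygen syn to C14) | C=C(B1OC(C)(C)C(C)(C)O1)[C@H]2[C@@H](OC(=O)OC)/C=C(\C)CC/C=C(/C)CC/C=C(\C)[C@@H](O[Si](C)(C)C(C)(C)C)C2
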